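The data were generated by integration for substances that don't exist, noise included.

| setting | alpha | epsilon | flask |
|---|---|---|---|
| starting material | 2.1 M | 1.5 M | 1.5 M |
| free catalyst | 1.5 mM | 0.75 mM | 1.5 mM |
| remark | run made earlier | run made earlier |  |

- alpha (time / min: product / %, starting material / %): 3.00: 48.6, 52.1; 5.00: 62.8, 37.0; 10.0: 79.3, 21.6; 20.0: 89.0, 12.1; 40.0: 89.7, 8.8
- epsilon (time / min: product / %, starting material / %): 3.00: 25.8, 72.3; 10.0: 54.6, 46.9; 15.0: 60.1, 38.1; 25.0: 67.1, 33.4; 40.0: 69.7, 32.6

(each reading ± 1 percentage point)

- factor on the rate of making product when 50% of the starting material are converted if free catalyst is charged twice over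
- factor on the rate when 50% of the starting material are converted if free catalyst is charged at 8.0 mM instead

The ratio of charge to remainder shows how far a run got: in the alpha run it is 11.4 after 40.0 min. I call its natural logarithm, 2.43, the reach: the logarithm of charge over remainder that one catalyst charge delivers in its working life. That is 1.06 powers of ten, read from a reading good to 1 percentage point.

The epsilon run reads a reach of 1.12, so the alpha run reaches twice as far on twice the catalyst charge, though its starting material differs too. I take the reach to follow the catalyst charge and give the new flask, with the catalyst charge of the alpha run, the same reach.

I take the starting material to fall pseudo-first-order, with a constant that sinks with the free catalyst. The logarithm gained so far, over the reach, is then the share of free catalyst lost. The first readings give a decay constant of 0.104 /min in the alpha run and 0.114 /min in the epsilon run.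

My ladder for the flask has three rungs. I reckon a catalyst life of 9.60 min from the alpha run. Fresh catalyst needs 3.95 min per unit of logarithm, which is shorter than that life, and the life is shorter than the 40.0 min of the last reading. At 50% conversion, reached at 3.22 min, ln(2) of the reach is used, so 71.5% of the free catalyst remains.

A larger charge lengthens the reach and raises that share, so I reckon factors of 2.40 and 7.06. The forecast gives 2.4 and 7.1, holding that “the catalyst dies in time”.

The flask gives 2.41 and 7.13.

    starting material + free catalyst → free catalyst + product (k = 169 /M/min)
    free catalyst → spent catalyst (k = 0.107 /min)

At 3.00 min the flask holds 52.2% starting material, 72.5% free catalyst and 27.5% spent catalyst, which neither factor shows. The reach, applied to that starting material, gives 73.2% free catalyst. With twice the free catalyst, the reach gives a factor of 0.458 on the time to 50% conversion, and that run gives 0.457.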